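## Retrosynthetic overview

1. Numbering: bicyclo[3.3.1]nonane C1 (prenyl bridgehead), C2(=O), C3 (isobutyryl), C4(OH), C5 (methyl bridgehead), C6, C7, C8 (CMe2), C9 (bridging C=O). Enabling feature: ring A (C1–C2–C3–C4–C5–C9) is a C-cyclised polyketide whose carbonyl carbons C9, C2, C4 alternate with C1, C3, C5, so C5–C9 and C3–C4 are both acyl–α-carbon (Claisen) bonds.
2. Key disconnection (polyketide logic, C-cyclisation in place of O-cyclisation): C5–C9 and C3–C4 lead back to the 3,3-disubstituted 6-isopropyl-2H-pyran-2,4(3H)-dione 15. In 15, C9 is the enol-lactone carbonyl, C2–C3 and the isobutyryl group are the pyranone, and C4–C5 is a tethered propanoate.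
3. C7 is set last: its prenyl group and stereocentre come from a 7-methylidene group by exo-face hydroboration and B-alkyl Suzuki coupling. The C1 prenyl group comes from a butenyl group by cross-metathesis.
4. C1 and the C1–C8 bond come from two Claisen rearrangements on 4-hydroxy-6-isopropyl-2-pyranone, the second with 1,3-chirality transfer from (S)-but-3-en-2-ol.
5. Ring order: pyranone (temporary, steps 1–2), then ring B (C1–C8–C7–C6–C5–C9), then ring A; rings B and A both close in step 10.

Key step: step 10

Assumption: the α-methyl ester carbon (later C5) is carried as a mixture of epimers in 10–15 because it is enolised in step 10, so it has no descriptor there; the target is written in the enol tautomer of the given SMILES.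

## Route

Step 1
Reactants: 1 2,2,6-trimethyl-4H-1,3-dioxin-4-one; 2 2-methylpropanoyl chloride
Product: 3 2,2-dimethyl-6-(3-methyl-2-oxobutyl)-4H-1,3-dioxin-4-one
Conditions: 1 (2.0 equiv), LiN(i-Pr)2 (2.0 equiv), THF, −78 °C; then 2 (1.0 equiv), −78 to −20 °C; aq. NH4Cl
Reagents that add atoms: none
Why: γ-selective C-acylation of the lithium dienolate of the dioxinone (vinylogous Claisen acylation) is a standard entry to 6-(2-oxoalkyl)dioxinones; the second equivalent of dienolate takes up the proton of the more acidic product.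

Step 2
Reactants: 3 2,2-dimethyl-6-(3-methyl-2-oxobutyl)-4H-1,3-dioxin-4-one
Product: 5 4-hydroxy-6-(propan-2-yl)-2H-pyran-2-one, via acylketene 4 (not isolated)
Conditions: toluene, 110 °C
Reagents that add atoms: none
Why: thermal retro-[4+2] loss of acetone gives acylketene 4, which should be trapped by the enol oxygen of the side-chain ketone (six-membered lactonisation) to give the 4-hydroxy-2-pyranone; no stereocentre is involved.

Step 3
Reactants: 6 diethyl 2-(propan-2-ylidene)propanedioate
Product: 7 2-(propan-2-ylidene)propane-1,3-diol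
Conditions: i-Bu2AlH (4.5 equiv), CH2Cl2, −78 to 0 °C; aqueous potassium sodium tartrate work-up
Reagents that add atoms: none
Why: 1,2-reduction of both conjugated esters by the aluminium hydride should give the allylic diol (ester-to-alcohol reduction); low temperature is chosen to suppress conjugate reduction.

Step 4
Reactants: 7 2-(propan-2-ylidene)propane-1,3-diol
Product: 8 1-bromo-2-(bromomethyl)-3-methylbut-2-ene
Conditions: PBr3 (0.8 equiv), Et2O, 0 °C
Reagents that add atoms: phosphorus tribromide, BrP(Br)Br
Why: primary allylic alcohols are converted into bromides by PBr3 (nucleophilic substitution through the phosphite ester); any tertiary bromide from SN2' delivery should equilibrate to the more stable primary dibromide with the tetrasubstituted alkene.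

Step 5
Reactants: 9 methyl propanoate; 8 1-bromo-2-(bromomethyl)-3-methylbut-2-ene
Product: 10 methyl 4-(bromomethyl)-2,5-dimethylhex-4-enoate (racemic)
Conditions: 9, LiN(i-Pr)2 (1.05 equiv), THF, −78 °C; then added to 8 (3 equiv), THF/DMPU, −78 to −20 °C
Reagents that add atoms: none
Why: SN2 alkylation of the lithium ester enolate by the primary allylic bromide, with the excess of symmetrical dibromide limiting double alkylation; the new stereocentre (later C5) is left racemic on purpose.

Step 6
Reactants: 5 4-hydroxy-6-(propan-2-yl)-2H-pyran-2-one; 10 methyl 4-(bromomethyl)-2,5-dimethylhex-4-enoate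
Product: 11 methyl 2,5-dimethyl-4-({[2-oxo-6-(propan-2-yl)-2H-pyran-4-yl]oxy}methyl)hex-4-enoate
Conditions: K2CO3 (1.5 equiv), acetone, 56 °C
Reagents that add atoms: none
Why: Williamson-type O-alkylation of the acidic hydroxypyranone with a primary allylic bromide; either oxygen regioisomer (4-alkoxy-2-pyranone or 2-alkoxy-4-pyranone) is an allyl vinyl ether towards C3 and should converge in step 7.

Step 7
Reactants: 11 methyl 2,5-dimethyl-4-({[2-oxo-6-(propan-2-yl)-2H-pyran-4-yl]oxy}methyl)hex-4-enoate
Product: 12 methyl 4-{2-[4-hydroxy-2-oxo-6-(propan-2-yl)-2H-pyran-3-yl]propan-2-yl}-2-methylpent-4-enoate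
Conditions: N,N-diethylaniline, 150 °C
Reagents that add atoms: none
Why: aromatic-type Claisen rearrangement ([3,3]) delivers the CMe2 terminus to C3 of the pyranone, forming the C1–C8 bond and moving the alkene to the exocyclic methylidene, and the product tautomerises back to the hydroxypyranone; the basic solvent is chosen to suppress acid-catalysed addition of the enol to the new alkene.

Step 8
Reactants: 12 methyl 4-{2-[4-hydroxy-2-oxo-6-(propan-2-yl)-2H-pyran-3-yl]propan-2-yl}-2-methylpent-4-enoate; 13 (S)-but-3-en-2-ol
Product: 14 methyl 4-{2-[4-{[(2R)-but-3-en-2-yl]oxy}-2-oxo-6-(propan-2-yl)-2H-pyran-3-yl]propan-2-yl}-2-methylpent-4-enoate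
Conditions: PPh3, diisopropyl azodicarboxylate, THF, 0 to 23 °C
Reagents that add atoms: none
Why: Mitsunobu etherification of the acidic enol with the secondary allylic alcohol proceeds by SN2 with inversion, so the (S)-alcohol should give the (R)-ether; the 4-O-ether is required, and the 2-alkoxy-4-pyranone isomer (which would transfer chirality in the opposite sense) and any SN2' ether are removed by chromatography.

Step 9
Reactants: 14 methyl 4-{2-[4-{[(2R)-but-3-en-2-yl]oxy}-2-oxo-6-(propan-2-yl)-2H-pyran-3-yl]propan-2-yl}-2-methylpent-4-enoate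
Product: 15 methyl 4-{2-[(3S)-3-[(2E)-but-2-en-1-yl]-2,4-dioxo-6-(propan-2-yl)-3,4-dihydro-2H-pyran-3-yl]propan-2-yl}-2-methylpent-4-enoate
Conditions: toluene, 110 °C
Reagents that add atoms: none
Why: dearomatising Claisen rearrangement ([3,3]) through a chair transition state with the methyl group pseudo-equatorial should transfer the chirality of the (R)-ether carbon to C3 of the pyranone (1,3-chirality transfer), giving the (S)-quaternary centre (C1 of the target) next to the quaternary CMe2 carbon and an (E)-butenyl group; the product cannot re-aromatise.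

Step 10
Reactants: 15 methyl 4-{2-[(3S)-3-[(2E)-but-2-en-1-yl]-2,4-dioxo-6-(propan-2-yl)-3,4-dihydro-2H-pyran-3-yl]propan-2-yl}-2-methylpent-4-enoate
Product: 17 (1R,5R)-1-[(2E)-but-2-en-1-yl]-4-hydroxy-5,8,8-trimethyl-7-methylidene-3-(2-methylpropanoyl)bicyclo[3.3.1]non-3-ene-2,9-dione, via cyclohexanone diketo ester 16 (not isolated)
Conditions: LiN(SiMe3)2 (1.2 equiv), THF, −78 to 23 °C; then NaOMe (0.2 equiv), MeOH, 50 °C; aq. HCl
Reagents that add atoms: none
Why: Deprotonation of the ester α-CH gives the C5 enolate, which attacks the enol-lactone carbonyl C9 (Claisen acyl transfer, 6-exo-trig, closing ring B C1–C8–C7–C6–C5–C9); collapse of the tetrahedral intermediate expels the ring oxygen as the 1,3-diketonate of 16, whose central carbon C3 then attacks the C4 methyl ester (Dieckmann-type condensation, 6-(enolendo)-exo-trig, closing ring A) with loss of methoxide, and deprotonation of the β-triketone makes the sequence irreversible. The closest known reaction types are the opening of enol lactones by carbanions with recyclisation of the liberated enolate (Fujimoto–Belleau reaction, carbanion-induced ring transformations of 2-pyranones) and the Dieckmann closure of the trione ring of bicyclo[3.3.1]nonane-2,4,9-triones from cis-2-acyl-6-alkoxycarbonylcyclohexanones. C1 is not touched, and it controls the new quaternary centre C5: ring A can only span cis-1,3-diaxial positions of ring B, so only the diastereomer of 16 with the ester cis to the acyl arm can close. The trans isomer, and any substrate deprotonated at the isopropyl CH, should be returned in the methoxide stage through reversible retro-Claisen/Claisen steps (opening to the C9 methyl ester and re-closure), so that material is funnelled to the one product that leaves the equilibria as its enolate. The step needs attack at the lactone carbonyl C9 rather than at the vinylogous-ester ketone C2, which the substrate secures because C9 is an activated enol ester with a diketonate leaving group whereas aldol addition to C2 is reversible; C- over O-acylation in the second closure follows in the same way, because an enol ester formed there is reopened by methoxide.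

Step 11
Reactants: 17 (1R,5R)-1-[(2E)-but-2-en-1-yl]-4-hydroxy-5,8,8-trimethyl-7-methylidene-3-(2-methylpropanoyl)bicyclo[3.3.1]non-3-ene-2,9-dione; 18 2-methylbut-2-ene
Product: 19 (1R,5R)-4-hydroxy-5,8,8-trimethyl-7-methylidene-1-(3-methylbut-2-en-1-yl)-3-(2-methylpropanoyl)bicyclo[3.3.1]non-3-ene-2,9-dione
Conditions: second-generation Grubbs catalyst (5 mol %), 18 (large excess), CH2Cl2, 40 °C
Reagents that add atoms: none
Why: olefin cross-metathesis of the 1,2-disubstituted butenyl group with 2-methylbut-2-ene should give the prenyl group; the methylidene next to a quaternary carbon is inert, and ring closure onto it is excluded in the bicycle because it would place a double bond at a bridgehead (which is why the metathesis is not run on 15, where cyclopentene formation would compete).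

Step 12
Reactants: 19 (1R,5R)-4-hydroxy-5,8,8-trimethyl-7-methylidene-1-(3-methylbut-2-en-1-yl)-3-(2-methylpropanoyl)bicyclo[3.3.1]non-3-ene-2,9-dione; 20 1-bromo-2-methylprop-1-ene
Product: 22 (1R,5R,7R)-4-hydroxy-5,8,8-trimethyl-1,7-bis(3-methylbut-2-en-1-yl)-3-(2-methylpropanoyl)bicyclo[3.3.1]non-3-ene-2,9-dione, via B-alkyl-9-BBN adduct 21 (not isolated)
Conditions: 9-BBN (2.5 equiv), THF, 0 to 40 °C; then Pd(dppf)Cl2 (10 mol %), aq. K3PO4, 20 (3 equiv), DMF, 60 °C; aq. HCl
Reagents that add atoms: none
Why: hydroboration of the exocyclic methylidene with 9-BBN from the open exo face of ring B (the endo face is screened by C3 of ring A) should place hydrogen exo and the CH2–B group endo at C7, setting the 7R centre, and B-alkyl Suzuki–Miyaura coupling with the vinyl bromide completes the prenyl group; 9-BBN should leave the trisubstituted prenyl alkene alone, and the first equivalent is taken up by the acidic enol as a borinate that is cleaved on work-up.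

## Compound list

1 | 2,2,6-trimethyl-4H-1,3-dioxin-4-one | CC1=CC(=O)OC(C)(C)O1 | starting material
2 | 2-methylpropanoyl chloride | CC(C)C(Cl)=O | starting material
3 | 2,2-dimethyl-6-(3-methyl-2-oxobutyl)-4H-1,3-dioxin-4-one | CC(C)C(=O)CC1=CC(=O)OC(C)(C)O1 | intermediate
4 | 6-methyl-3,5-dioxohept-1-en-1-one (acylketene) | CC(C)C(=O)CC(=O)C=C=O | intermediate (not isolated)
5 | 4-hydroxy-6-(propan-2-yl)-2H-pyran-2-one | CC(C)C1=CC(O)=CC(=O)O1 | intermediate
6 | diethyl 2-(propan-2-ylidene)propanedioate | CCOC(=O)C(=C(C)C)C(=O)OCC | starting material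
7 | 2-(propan-2-ylidene)propane-1,3-diol | CC(C)=C(CO)CO | intermediate
8 | 1-bromo-2-(bromomethyl)-3-methylbut-2-ene | CC(C)=C(CBr)CBr | intermediate
9 | methyl propanoate | CCC(=O)OC | starting material
10 | methyl 4-(bromomethyl)-2,5-dimethylhex-4-enoate (racemic) | COC(=O)C(C)CC(CBr)=C(C)C | intermediate
11 | methyl 2,5-dimethyl-4-({[2-oxo-6-(propan-2-yl)-2H-pyran-4-yl]oxy}methyl)hex-4-enoate | COC(=O)C(C)CC(COC1=CC(=O)OC(C(C)C)=C1)=C(C)C | intermediate
12 | methyl 4-{2-[4-hydroxy-2-oxo-6-(propan-2-yl)-2H-pyran-3-yl]propan-2-yl}-2-methylpent-4-enoate | COC(=O)C(C)CC(=C)C(C)(C)C1=C(O)C=C(C(C)C)OC1=O | intermediate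
13 | (S)-but-3-en-2-ol | C[C@H](O)C=C | starting material
14 | methyl 4-{2-[4-{[(2R)-but-3-en-2-yl]oxy}-2-oxo-6-(propan-2-yl)-2H-pyran-3-yl]propan-2-yl}-2-methylpent-4-enoate | COC(=O)C(C)CC(=C)C(C)(C)C1=C(O[C@H](C)C=C)C=C(C(C)C)OC1=O | intermediate
15 | methyl 4-{2-[(3S)-3-[(2E)-but-2-en-1-yl]-2,4-dioxo-6-(propan-2-yl)-3,4-dihydro-2H-pyran-3-yl]propan-2-yl}-2-methylpent-4-enoate | COC(=O)C(C)CC(=C)C(C)(C)[C@]1(C/C=C/C)C(=O)OC(C(C)C)=CC1=O | intermediate
16 | methyl (1S,3S)-3-[(2E)-but-2-en-1-yl]-1,4,4-trimethyl-5-methylidene-3-(4-methyl-3-oxopentanoyl)-2-oxocyclohexane-1-carboxylate (ester cis to the acyl arm; present as its diketonate) | C=C1C[C@](C)(C(=O)OC)C(=O)[C@](C/C=C/C)(C(=O)CC(=O)C(C)C)C1(C)C | intermediate (not isolated)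
17 | (1R,5R)-1-[(2E)-but-2-en-1-yl]-4-hydroxy-5,8,8-trimethyl-7-methylidene-3-(2-methylpropanoyl)bicyclo[3.3.1]non-3-ene-2,9-dione | C=C1C[C@@]2(C)C(=O)[C@](C/C=C/C)(C(=O)C(C(=O)C(C)C)=C2O)C1(C)C | intermediate
18 | 2-methylbut-2-ene | CC=C(C)C | starting material
19 | (1R,5R)-4-hydroxy-5,8,8-trimethyl-7-methylidene-1-(3-methylbut-2-en-1-yl)-3-(2-methylpropanoyl)bicyclo[3.3.1]non-3-ene-2,9-dione | C=C1C[C@@]2(C)C(=O)[C@](CC=C(C)C)(C(=O)C(C(=O)C(C)C)=C2O)C1(C)C | intermediate
20 | 1-bromo-2-methylprop-1-ene | CC(C)=CBr | starting material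
21 | (1R,5R,7R)-7-[(9-borabicyclo[3.3.1]nonan-9-yl)methyl]-4-[(9-borabicyclo[3.3.1]nonan-9-yl)oxy]-5,8,8-trimethyl-1-(3-methylbut-2-en-1-yl)-3-(2-methylpropanoyl)bicyclo[3.3.1]non-3-ene-2,9-dione | C1CCC2CCCC1B2C[C@@H]1C[C@@]2(C)C(=O)[C@](CC=C(C)C)(C(=O)C(C(=O)C(C)C)=C2OB2C3CCCC2CCC3)C1(C)C | intermediate (not isolated)
22 | (1R,5R,7R)-4-hydroxy-5,8,8-trimethyl-1,7-bis(3-methylbut-2-en-1-yl)-3-(2-methylpropanoyl)bicyclo[3.3.1]non-3-ene-2,9-dione | CC(C)=CC[C@@H]1C[C@@]2(C)C(=O)[C@](CC=C(C)C)(C(=O)C(C(=O)C(C)C)=C2O)C1(C)C | target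

## Step count and risks

Total step count: 12. Longest linear sequence: 10 steps (6 to 22, steps 3–12).

Steps most likely to fail:

Step 10 (key step). The cascade may stall after the first acyl transfer if the stabilised diketonate attacks the hindered ester too slowly. Enolisation may also occur at the isopropyl CH of the pyranone instead of the ester, or the return of the trans isomer may be inefficient. Fallback: the enol lactone is given up as the activating group. Starting from 15, NaOMe (1.1 equiv) in MeOH at 0 °C should open the lactone to dimethyl (2S)-2-[(2E)-but-2-en-1-yl]-3,3,6-trimethyl-4-methylidene-2-(4-methyl-3-oxopentanoyl)heptanedioate F1, the open-chain triketide diester. F1 is isolated and cyclised under fully equilibrating conditions (NaOMe, 3 equiv, MeOH/toluene, 80 °C) by two consecutive Dieckmann condensations, which returns to the route at 17.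

Step 9. The 1,3-chirality transfer may be eroded if the tert-alkyl group on the migration terminus forces a boat transition state, or if the secondary allylic ether ionises before the sigmatropic shift; unclean formation of the 4-O-ether in step 8 would have the same effect. Fallback: the quaternary centre is set under catalyst control. Starting from 12, allyl chloroformate and Et3N (CH2Cl2, 0 °C) give methyl 2-methyl-4-{2-[2-oxo-6-(propan-2-yl)-4-{[(prop-2-en-1-yloxy)carbonyl]oxy}-2H-pyran-3-yl]propan-2-yl}pent-4-enoate F2. Palladium-catalysed decarboxylative asymmetric allylic alkylation (Pd2(dba)3, 2.5 mol %, t-Bu-PHOX, 6 mol %, THF, 25 °C; the ligand enantiomer to be chosen for the (S)-centre) should give methyl 4-{2-[(3S)-2,4-dioxo-6-(propan-2-yl)-3-(prop-2-en-1-yl)-3,4-dihydro-2H-pyran-3-yl]propan-2-yl}-2-methylpent-4-enoate F3. F3 is taken through the conditions of step 10 to (1R,5R)-4-hydroxy-5,8,8-trimethyl-7-methylidene-3-(2-methylpropanoyl)-1-(prop-2-en-1-yl)bicyclo[3.3.1]non-3-ene-2,9-dione F4. Cross-metathesis of F4 with 18 under the conditions of step 11 returns to the route at 19.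

Step 12. The acidic β-triketone may consume the borane, a ring carbonyl may be reduced, or the diketonate may sequester the palladium catalyst so that the coupling stalls; facial selectivity is not the concern. Fallback: a hydroformylation/olefination pair without boron or palladium. Starting from 19, rhodium-catalysed hydroformylation (Rh(acac)(CO)2, 2 mol %, PPh3, CO/H2 1:1, 20 bar, toluene, 80 °C) should add hydrogen to C7 from the same exo face and the formyl group to the terminal carbon, giving 2-[(1R,5R,7S)-4-hydroxy-5,8,8-trimethyl-1-(3-methylbut-2-en-1-yl)-3-(2-methylpropanoyl)-2,9-dioxobicyclo[3.3.1]non-3-en-7-yl]acetaldehyde F5. Wittig olefination of F5 with isopropylidenetriphenylphosphorane (from isopropyltriphenylphosphonium iodide and n-BuLi, 2.2 equiv, THF, 0 °C; the first equivalent deprotonates the enol) returns to the route at 22.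

## Further compounds

F1 | step 10 | dimethyl (2S)-2-[(2E)-but-2-en-1-yl]-3,3,6-trimethyl-4-methylidene-2-(4-methyl-3-oxopentanoyl)heptanedioate | COC(=O)C(C)CC(=C)C(C)(C)[C@](C/C=C/C)(C(=O)OC)C(=O)CC(=O)C(C)C
F2 | step 9 | methyl 2-methyl-4-{2-[2-oxo-6-(propan-2-yl)-4-{[(prop-2-en-1-yloxy)carbonyl]oxy}-2H-pyran-3-yl]propan-2-yl}pent-4-enoate | COC(=O)C(C)CC(=C)C(C)(C)C1=C(OC(=O)OCC=C)C=C(C(C)C)OC1=O
F3 | step 9 | methyl 4-{2-[(3S)-2,4-dioxo-6-(propan-2-yl)-3-(prop-2-en-1-yl)-3,4-dihydro-2H-pyran-3-yl]propan-2-yl}-2-methylpent-4-enoate | COC(=O)C(C)CC(=C)C(C)(C)[C@]1(CC=C)C(=O)OC(C(C)C)=CC1=O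
F4 | step 9 | (1R,5R)-4-hydroxy-5,8,8-trimethyl-7-methylidene-3-(2-methylpropanoyl)-1-(prop-2-en-1-yl)bicyclo[3.3.1]non-3-ene-2,9-dione | C=C1C[C@@]2(C)C(=O)[C@](CC=C)(C(=O)C(C(=O)C(C)C)=C2O)C1(C)C
F5 | step 12 | 2-[(1R,5R,7S)-4-hydroxy-5,8,8-trimethyl-1-(3-methylbut-2-en-1-yl)-3-(2-methylpropanoyl)-2,9-dioxobicyclo[3.3.1]non-3-en-7-yl]acetaldehyde | O=CC[C@@H]1C[C@@]2(C)C(=O)[C@](CC=C(C)C)(C(=O)C(C(=O)C(C)C)=C2O)C1(C)C
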